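Take a closed, stirred vessel at constant temperature, charge it with Z, the limiting reagent, and keep a ledger of where each mole of Z goes.

| flask | Z | time |
|---|---|---|
| birch | 0.0020 M | 2.5 d |
| alder | 0.0060 M | 2.5 d |
| larch | 0.015 M | 2.5 d |
| cedar | 0.050 M | 2.5 d |

    Z → J (k1 = 4.5 h⁻¹)
    Z → E (k2 = 0.038 h⁻¹)
    J → X (k3 = 2.1 h⁻¹)
    Z + Q ⇌ Z.Q, settled at all times (K4 = 20 M⁻¹)
    J → E (k5 = 0.068 h⁻¹)
    Q → L (k6 = 9.6 × 10⁻⁵ h⁻¹)
    X → D (k7 = 0.074 h⁻¹)
    X → Q (k8 = 0.067 h⁻¹)

- percentages count the Z that a species holds: one Z.Q counts as two
- Q is meant together with its Z.Q
- in an amount of Q, one Z.Q counts as one Q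
- "hardly changes" means that all values lie within two and a half points (for a concentration: within two and a half percent of the largest)
- run time (birch): 2.5 d

* amount of Q at the end, in percent of the Z charged for birch, alder, larch, cedar, in this order
* how that number moves from the first to the last of them (rises all the way / falls, then rises / rises, then falls / hardly changes / falls all the way)

1. Open the account at Z. It leaves by two first-order steps, to J at 4.5 h⁻¹ and to E at 0.038 h⁻¹, so enter 99.2 % for J.

2. Follow J. It goes to X at 2.1 h⁻¹ and to E at 0.068 h⁻¹, so X receives 96.9 % of what J received.

3. Follow X. It goes to Q at 0.067 h⁻¹ and to D at 0.074 h⁻¹, so Q receives 47.5 % of what X received.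

4. Multiply the three entries to get 45.6 %. Call this the ledger share: the fraction of charged Z that reaches Q when each fork divides in the ratio of its rate constants. The other side of the book holds 3.95 % as E and 50.5 % as D.

5. Now test the binding, where concentration could enter. In cedar, the binding constant times the starting c(Z) is 1.00, but Q has to arrive through X. Z has a half-life of 0.153 h, and X has one of 4.92 h by its two exits together, so Z leaves much sooner than X delivers. After that one half-life of X, the same product in cedar has sunk to 2.05 × 10⁻¹⁰. Enter nothing for binding.

6. Close the books with the loss to L. Its half-life of 300 d is long against the run of 2.5 d, so charge the whole run as a small correction of 0.576 % of Q. That leaves 45.4 % as my figure for Q in birch, and I enter the same figure for each charge. Hold the ratio of the two half-lives, 32.2, against the cedar binding product, and the shape I commit to is hardly changes.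

The forecast gave 45.4 %, 45.4 %, 45.4 % and 45.4 %, shape hardly changes, holding that “the yield does not depend on concentration”.

The simulation gives 45.4 % for birch, 45.4 % for alder, 45.4 % for larch and 45.4 % for cedar, and the shape is hardly changes.

In birch, Z → J and J → X ran first, with the midpoints of their turnover at 0.153 h and 0.556 h, and by 1.25 d Z stood at 0 % and J at 0 %. X in birch, still 1.54 % then, went on dividing between Q and D until it stood at 0.0225 % after 2.50 d, while Q → L had taken 0.228 %. The ledger share less that L gives 45.4 % for birch. In cedar, Z.Q stood at 0 % at the end, and the ledger share less its L of 0.228 % gives 45.4 %, with Q at 45.4 %.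

Its constants are those of an exercise.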